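## Retrosynthetic overview

1. Target 24 ⇐ 17,19-diol 21 (double oxidation; C8 is epimerised to the equatorial 8α position at the 17-aldehyde stage) ⇐ 9β-vinyl decalin 18 + preformed bromobutenolide 19 (B-alkyl Suzuki coupling, C12–C13).
2. Decalin ⇐ acyclic (2E,8E,10E)-trienal 13 by an intramolecular Diels–Alder reaction: dienophile C9=C10 (geranial-type enal, C11 = CHO), diene C5=C6–C7=C8 (C17 as CH2OTBS), tether C1–C4. Bonds C5–C10 and C8–C9 form, rings A and B close in the same step, and C5, C9, C10 (and C8, as its epimer) arise from the single stereocentre C4.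
3. Feature that invites it: ring B carries the vicinal carbon branches C17 (on C8) and C11 (on C9) next to the quaternary C10–CH3, while C6 and C7 are bare CH2 groups. C9=C10 therefore maps onto an enal and the leftover alkene lands at C6=C7.
4. Trienal 13 ⇐ (S)-C4 hydroxy ester 7 (Takai iodo-olefination, then Suzuki coupling with boronate 10 for C7, C8, C17) ⇐ prochiral malonate 6 (catalytic desymmetrising reduction sets C4) ⇐ dimethyl methylmalonate 5 + iodide 4 (C1–C3, C9–C11, C20) from geranyl acetate 1.
5. Ring order: rings A and B together in step 9; the butenolide ring is brought in intact in step 13.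

Key step: step 9

Assumption and convention: positions follow labdane numbering (C1–C10 decalin, C11–C16 side chain and butenolide, C17 on C8, C18 = 4α-CH3, C19 = 4β-carboxyl carbon, C20 = 10β-CH3; β = the face of C20); boronate 10 and 3-bromofuran-2(5H)-one 19 are taken as catalogue compounds.

## Route

Step 1
Reactants: 1 geranyl acetate
Product: 3 (2E)-6-hydroxy-3-methylhex-2-en-1-yl acetate, via aldehyde 2 (not isolated)
Conditions: O3 (1.0 equiv, dye end point), CH2Cl2/MeOH, −78 °C; then NaBH4, −78 → 0 °C
Reagents that add atoms: ozone, [O-][O+]=O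
Why: Ozonolysis with reductive work-up; ozone should attack the electron-rich terminal trisubstituted alkene much faster than the 2,3-alkene deactivated by the allylic acetate, and borohydride reduces the aldehyde in the same flask, leaving the E-alkene untouched.

Step 2
Reactants: 3 (2E)-6-hydroxy-3-methylhex-2-en-1-yl acetate
Product: 4 (2E)-6-iodo-3-methylhex-2-en-1-yl acetate
Conditions: I2, PPh3, imidazole, CH2Cl2, 0 °C → rt
Reagents that add atoms: iodine, II
Why: Appel-type iodination of a primary alcohol (SN2 on the alkoxyphosphonium ion), with no effect on the acetate or the alkene.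

Step 3
Reactants: 4 (2E)-6-iodo-3-methylhex-2-en-1-yl acetate; 5 dimethyl 2-methylmalonate
Product: 6 dimethyl 2-[(4E)-6-acetoxy-4-methylhex-4-en-1-yl]-2-methylpropanedioate
Conditions: NaH, THF/DMF, 0 °C; then 4, rt → 50 °C
Reagents that add atoms: none
Why: Malonic ester alkylation (SN2 of the soft sodium enolate on the primary iodide) builds the C3–C4 bond and the prochiral quaternary C4.

Step 4
Reactants: 6 dimethyl 2-[(4E)-6-acetoxy-4-methylhex-4-en-1-yl]-2-methylpropanedioate
Product: 7 methyl (2S,6E)-8-acetoxy-2-(hydroxymethyl)-2,6-dimethyloct-6-enoate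
Conditions: Et2Zn (10 mol %), chiral tetradentate 2,6-bis(aminomethyl)phenol ligand with two diaryl(piperidin-2-yl)methanol arms (5 mol %, the enantiomer that gives (S)-7), HSi(OMe)3, THF, 0 °C → rt; then aq NH4F
Reagents that add atoms: none
Why: Catalytic desymmetrising hydrosilylation of a 2,2-disubstituted malonic ester by a dinuclear zinc hydride, which should reduce one enantiotopic ester group only (the chelating malonate is activated, the product hydroxy ester and the acetate are not) and so sets C4, the only stereocentre carried into the key step.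

Step 5
Reactants: 7 methyl (2S,6E)-8-acetoxy-2-(hydroxymethyl)-2,6-dimethyloct-6-enoate
Product: 8 methyl (2S,6E)-8-acetoxy-2-formyl-2,6-dimethyloct-6-enoate
Conditions: Dess–Martin periodinane, NaHCO3, CH2Cl2, 0 °C → rt
Reagents that add atoms: none
Why: Dess–Martin oxidation of the neopentyl alcohol; the α-carbon is quaternary, so the aldehyde cannot epimerise.

Step 6
Reactants: 8 methyl (2S,6E)-8-acetoxy-2-formyl-2,6-dimethyloct-6-enoate
Product: 9 methyl (2S,6E)-8-acetoxy-2-[(E)-2-iodoethenyl]-2,6-dimethyloct-6-enoate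
Conditions: CrCl2, CHI3, THF, 0 °C → rt
Reagents that add atoms: iodoform, IC(I)I
Why: Takai iodo-olefination (gem-dichromium reagent), which is E-selective, most strongly so for α-branched aldehydes, and tolerates esters; it adds C6.

Step 7
Reactants: 9 methyl (2S,6E)-8-acetoxy-2-[(E)-2-iodoethenyl]-2,6-dimethyloct-6-enoate; 10 (E)-tert-butyldimethyl{[3-(4,4,5,5-tetramethyl-1,3,2-dioxaborolan-2-yl)prop-2-en-1-yl]oxy}silane
Product: 12 methyl (2S,3E,5E)-7-[(tert-butyldimethylsilyl)oxy]-2-[(4E)-6-hydroxy-4-methylhex-4-en-1-yl]-2-methylhepta-3,5-dienoate, via acetate 11 (not isolated)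
Conditions: Pd(dppf)Cl2 (5 mol %), K3PO4, THF/H2O, 45 °C; then K2CO3, MeOH, rt
Reagents that add atoms: none
Why: Suzuki–Miyaura alkenyl–alkenyl coupling with retention at both partners gives the (E,E)-diene (C5–C8, C17), and the carbonate/methanol added afterwards removes the acetate by transesterification while the hindered methyl ester and the silyl ether stay.

Step 8
Reactants: 12 methyl (2S,3E,5E)-7-[(tert-butyldimethylsilyl)oxy]-2-[(4E)-6-hydroxy-4-methylhex-4-en-1-yl]-2-methylhepta-3,5-dienoate
Product: 13 methyl (2S,3E,5E)-7-[(tert-butyldimethylsilyl)oxy]-2-methyl-2-[(4E)-4-methyl-6-oxohex-4-en-1-yl]hepta-3,5-dienoate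
Conditions: MnO2, CH2Cl2, rt
Reagents that add atoms: none
Why: Allylic oxidation with MnO2 of the only free (allylic) alcohol, which keeps the E geometry of the enal as in the oxidation of geraniol to geranial.

Step 9
Reactants: 13 methyl (2S,3E,5E)-7-[(tert-butyldimethylsilyl)oxy]-2-methyl-2-[(4E)-4-methyl-6-oxohex-4-en-1-yl]hepta-3,5-dienoate
Product: 14 trans-octalin ester aldehyde (Δ6; 4α-CH3, 4β-CO2Me, 5α-H, 8β-CH2OTBS, 9β-CHO, 10β-CH3)
Conditions: Me2AlCl (1.5 equiv), CH2Cl2, −78 → −20 °C; aq Rochelle salt
Reagents that add atoms: none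
Why: Complexation of the formyl group by Me2AlCl lowers the LUMO of the C9=C10 enal and the C5=C6–C7=C8 diene adds across it in a concerted, asynchronous [4+2] cycloaddition in which the C5–C10 bond to the β-carbon (the future quaternary centre) runs ahead of C8–C9; the closest known reaction type is the Lewis acid-promoted intramolecular Diels–Alder reaction of (2E,8E,10E)-trienals (terminally activated 1,7,9-decatrienes) to trans-fused octalins, and trisubstituted dienophiles are known to deliver angular-methyl decalins in thermal variants. Ring A (C1–C5, C10) closes through the four-carbon tether C1–C4 in a chair-like array as C5–C10 forms, and ring B (C5–C10) is the new cyclohexene, its alkene left at C6=C7. The trans ring fusion (5α-H, 10β-CH3) follows from the endo transition state with the formyl group under the diene, the 9β-CHO from the E geometry of the enal and the 8β-CH2OTBS (cis to the formyl group) from the E geometry of C7=C8, all by suprafacial addition. The diene face is chosen by the only stereocentre of 13, C4: in the chair-like tether one C4 substituent must sit pseudo-axial, syn to the endo methyl group on C10 and near H6, and the flat, smaller ester group (also the poorer σ-donor) should take that site while the methyl group points anti to the incoming dienophile, which gives the 4β-CO2Me/10β-CH3 relationship. The step therefore needs endo selectivity, secured by the Lewis acid and the terminal activating group, and facial selectivity, secured by the CO2Me/CH3 difference at C4; the C8 centre comes out as the axial epimer by necessity and is inverted under thermodynamic control in step 14.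

Step 10
Reactants: 14 trans-octalin ester aldehyde
Product: 15 trans-decalin ester aldehyde (4α-CH3, 4β-CO2Me, 5α-H, 8β-CH2OTBS, 9β-CHO, 10β-CH3)
Conditions: H2 (1 atm), 10% Pd/C, EtOAc, rt
Reagents that add atoms: none
Why: Heterogeneous hydrogenation of the cis-disubstituted C6=C7 alkene, which creates no stereocentre and should leave the aliphatic aldehyde, the ester and the silyl ether alone.

Step 11
Reactants: 15 trans-decalin ester aldehyde
Product: 16 9β-vinyl decalin ester (4β-CO2Me, 8β-CH2OTBS, 9β-CH=CH2)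
Conditions: Ph3PCH3Br, KHMDS, THF, −78 → 0 °C
Reagents that add atoms: methyltriphenylphosphonium bromide, C[P+](c1ccccc1)(c1ccccc1)c1ccccc1.[Br-]
Why: Wittig methylenation adds C12; the non-stabilised ylide should add to the aldehyde faster than it enolises it at low temperature, so C9 is kept, and it does not react with the hindered ester.

Step 12
Reactants: 16 9β-vinyl decalin ester
Product: 18 9β-vinyl 17,19-diol (4β-CH2OH; 8β-CH2OH; 5α-H; 10β-CH3), via silyl ether alcohol 17 (not isolated)
Conditions: LiAlH4, THF, 0 °C → reflux; then 2 M HCl, THF/MeOH, rt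
Reagents that add atoms: none
Why: Hydride reduction of the hindered axial C19 ester to the neopentyl alcohol (which avoids a late hydrolysis of this ester next to the butenolide), followed by acid cleavage of the primary silyl ether in the work-up.

Step 13
Reactants: 18 9β-vinyl 17,19-diol; 19 3-bromofuran-2(5H)-one
Product: 21 17,19-dihydroxy butenolide (8β-CH2OH; side chain complete), via trialkylborane 20 (not isolated)
Conditions: 9-BBN (3.5 equiv), THF, rt; then 19, Pd(dppf)Cl2 (10 mol %), AsPh3, Cs2CO3, DMF/H2O, rt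
Reagents that add atoms: none
Why: Anti-Markovnikov hydroboration of the monosubstituted alkene with 9-BBN (the excess ties up both hydroxyl groups as borinates), then B-alkyl Suzuki–Miyaura coupling with the α-bromo enoate under the mild base/AsPh3 conditions used for base-sensitive α-halo enones, which forms C12–C13 and brings in the butenolide with its alkene already in place.

Step 14
Reactants: 21 17,19-dihydroxy butenolide
Product: 23 17,19-dialdehyde of the butenolide (equatorial 8α-CHO), via 8β-dialdehyde 22 (not isolated)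
Conditions: Dess–Martin periodinane, NaHCO3, CH2Cl2, rt; then, on the crude product, DBU (0.2 equiv), CH2Cl2, 0 °C → rt
Reagents that add atoms: none
Why: Dess–Martin oxidation of both primary alcohols, then base-mediated epimerisation through the enol of the 17-aldehyde moves the formyl group from the axial 8β site (syn-diaxial to the 10β-CH3) to the equatorial 8α site, which sets C8 of the target under thermodynamic control; the C19 aldehyde is not enolisable.

Step 15
Reactants: 23 17,19-dialdehyde of the butenolide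
Product: 24 target diacid (CNP0478950.1; 4β-CO2H, 8α-CO2H, 9β side chain, 16,15-olide)
Conditions: NaClO2, NaH2PO4, 2-methylbut-2-ene, t-BuOH/H2O, rt
Reagents that add atoms: sodium chlorite, [Na+].[O-]Cl=O
Why: Pinnick oxidation of both aldehydes under buffered, weakly acidic conditions, which should neither epimerise C8 nor touch the electron-poor butenolide alkene (hypochlorite is scavenged by the added alkene).

## Compound list

1 | geranyl acetate, (2E)-3,7-dimethylocta-2,6-dien-1-yl acetate | CC(=O)OC/C=C(\C)CCC=C(C)C | starting material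
2 | (4E)-6-acetoxy-4-methylhex-4-enal | CC(=O)OC/C=C(\C)CCC=O | intermediate
3 | (2E)-6-hydroxy-3-methylhex-2-en-1-yl acetate | CC(=O)OC/C=C(\C)CCCO | intermediate
4 | (2E)-6-iodo-3-methylhex-2-en-1-yl acetate | CC(=O)OC/C=C(\C)CCCI | intermediate
5 | dimethyl 2-methylmalonate | COC(=O)C(C)C(=O)OC | starting material
6 | dimethyl 2-[(4E)-6-acetoxy-4-methylhex-4-en-1-yl]-2-methylpropanedioate | CC(=O)OC/C=C(\C)CCCC(C)(C(=O)OC)C(=O)OC | intermediate
7 | methyl (2S,6E)-8-acetoxy-2-(hydroxymethyl)-2,6-dimethyloct-6-enoate | CC(=O)OC/C=C(\C)CCC[C@](C)(C(=O)OC)CO | intermediate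
8 | methyl (2S,6E)-8-acetoxy-2-formyl-2,6-dimethyloct-6-enoate | CC(=O)OC/C=C(\C)CCC[C@](C)(C(=O)OC)C=O | intermediate
9 | methyl (2S,6E)-8-acetoxy-2-[(E)-2-iodoethenyl]-2,6-dimethyloct-6-enoate | CC(=O)OC/C=C(\C)CCC[C@](C)(C(=O)OC)/C=C/I | intermediate
10 | (E)-tert-butyldimethyl{[3-(4,4,5,5-tetramethyl-1,3,2-dioxaborolan-2-yl)prop-2-en-1-yl]oxy}silane | CC(C)(C)[Si](C)(C)OC/C=C/B1OC(C)(C)C(C)(C)O1 | starting material
11 | methyl (2S,3E,5E)-2-[(4E)-6-acetoxy-4-methylhex-4-en-1-yl]-7-[(tert-butyldimethylsilyl)oxy]-2-methylhepta-3,5-dienoate | CC(=O)OC/C=C(\C)CCC[C@](C)(C(=O)OC)/C=C/C=C/CO[Si](C)(C)C(C)(C)C | intermediate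
12 | methyl (2S,3E,5E)-7-[(tert-butyldimethylsilyl)oxy]-2-[(4E)-6-hydroxy-4-methylhex-4-en-1-yl]-2-methylhepta-3,5-dienoate | OC/C=C(\C)CCC[C@](C)(C(=O)OC)/C=C/C=C/CO[Si](C)(C)C(C)(C)C | intermediate
13 | methyl (2S,3E,5E)-7-[(tert-butyldimethylsilyl)oxy]-2-methyl-2-[(4E)-4-methyl-6-oxohex-4-en-1-yl]hepta-3,5-dienoate | O=C/C=C(\C)CCC[C@](C)(C(=O)OC)/C=C/C=C/CO[Si](C)(C)C(C)(C)C | intermediate
14 | trans-octalin ester aldehyde: C6=C7 alkene, 4α-CH3, 4β-CO2Me, 5α-H, 8β-CH2OTBS, 9β-CHO, 10β-CH3 | C[C@]12CCC[C@](C)(C(=O)OC)[C@@H]1C=C[C@H](CO[Si](C)(C)C(C)(C)C)[C@@H]2C=O | intermediate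
15 | trans-decalin ester aldehyde: 4α-CH3, 4β-CO2Me, 5α-H, 8β-CH2OTBS, 9β-CHO, 10β-CH3 | C[C@]12CCC[C@](C)(C(=O)OC)[C@@H]1CC[C@H](CO[Si](C)(C)C(C)(C)C)[C@@H]2C=O | intermediate
16 | 9β-vinyl decalin ester: 4β-CO2Me, 8β-CH2OTBS, 9β-CH=CH2 | C[C@]12CCC[C@](C)(C(=O)OC)[C@@H]1CC[C@H](CO[Si](C)(C)C(C)(C)C)[C@@H]2C=C | intermediate
17 | 9β-vinyl decalin 19-alcohol 17-silyl ether: 4β-CH2OH, 8β-CH2OTBS | C[C@]12CCC[C@](C)(CO)[C@@H]1CC[C@H](CO[Si](C)(C)C(C)(C)C)[C@@H]2C=C | intermediate
18 | 9β-vinyl decalin 17,19-diol: 4β-CH2OH, 8β-CH2OH | C[C@]12CCC[C@](C)(CO)[C@@H]1CC[C@H](CO)[C@@H]2C=C | intermediate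
19 | 3-bromofuran-2(5H)-one | O=C1OCC=C1Br | starting material
20 | C12 B-alkyl-9-BBN adduct of 18, both hydroxyl groups as 9-BBN borinates | C[C@]12CCC[C@](C)(COB3C4CCCC3CCC4)[C@@H]1CC[C@H](COB3C4CCCC3CCC4)[C@@H]2CCB3C4CCCC3CCC4 | intermediate
21 | 17,19-dihydroxy butenolide: 4β-CH2OH, 8β-CH2OH, 9β-CH2CH2-(2-oxo-2,5-dihydrofuran-3-yl) | C[C@]12CCC[C@](C)(CO)[C@@H]1CC[C@H](CO)[C@@H]2CCC1=CCOC1=O | intermediate
22 | 17,19-dialdehyde, axial 8β-CHO | C[C@]12CCC[C@](C)(C=O)[C@@H]1CC[C@H](C=O)[C@@H]2CCC1=CCOC1=O | intermediate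
23 | 17,19-dialdehyde, equatorial 8α-CHO | C[C@]12CCC[C@](C)(C=O)[C@@H]1CC[C@@H](C=O)[C@@H]2CCC1=CCOC1=O | intermediate
24 | target, 8βH-labd-13-en-16,15-olide-17,19-dioic acid (CNP0478950.1) | C[C@]12CCC[C@](C)(C(=O)O)[C@@H]1CC[C@@H](C(=O)O)[C@@H]2CCC1=CCOC1=O | target

## Step count and risks

Total step count: 15. Longest linear sequence: 15 steps (1 → 24); compounds 5, 10 and 19 enter as catalogue reagents.

Steps most likely to fail:

1. Step 9 (intramolecular Diels–Alder reaction). The cycloaddition at the congested C5–C10 bond may be too slow at temperatures at which the Lewis acid leaves the dienylic silyl ether and the E geometry of the enal intact, and the C4 centre may discriminate the two diene faces only moderately. The fallback sets out from 13 and comes back at 14. The enal is converted with 1,2-bis(trimethylsilyloxy)ethane and catalytic TMSOTf (CH2Cl2, −78 °C) into the dioxolane triene F1. More TMSOTf (or catalytic TfOH) at −78 → −40 °C ionises the acetal to a 2-alkenyl-1,3-dioxolan-2-ylium ion, a much stronger dienophile whose charge sits on the tertiary C10, and the ionic intramolecular [4+2] cyclisation should give the dioxolane adduct F2. Mild hydrolysis (PPTS, wet acetone) then gives 14.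

2. Step 4 (desymmetrising reduction). The catalyst may distinguish the methyl group from the long alkyl chain poorly, giving low enantiomeric purity at C4, or the acetate may be partly reduced. The fallback sets out from 6 and comes back at 7. Pig liver esterase (phosphate buffer, pH 7.5, pH-stat) hydrolyses one enantiotopic methyl ester and the acetate to give the hydroxy half-ester F3, assumed to be the (2R)-acid by analogy with the chain-length trend known for 2-alkyl-2-methylmalonates. LiBH4 (THF, on the lithium carboxylate) reduces only the remaining ester to give the dihydroxy acid F4. TMSCHN2 (MeOH/toluene) gives the dihydroxy ester F5, and selective acetylation of the unhindered allylic hydroxyl group (Ac2O 1.05 equiv, 2,4,6-collidine, CH2Cl2, −40 °C) gives 7.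

3. Step 13 (B-alkyl Suzuki coupling). The bromobutenolide may decompose under the basic coupling conditions, or the hindered alkylborane may transmetalate slowly and protodeboronate. The fallback sets out from 18 and comes back at 21. Silylation of both hydroxyl groups (TBSOTf, 2,6-lutidine) gives the bis-silyl ether F6; 9-BBN then NaOH/H2O2 gives the C12 alcohol F7; Dess–Martin oxidation gives the C12 aldehyde F8. A Horner–Wadsworth–Emmons reaction with diethyl (2-oxotetrahydrofuran-3-yl)phosphonate (NaH, THF) gives the (E)-α-alkylidene lactone F9. RhCl3·3H2O (cat.) in refluxing EtOH moves the exocyclic alkene into the ring to give the bis-silyl butenolide F10, and HF·pyridine removes both silyl groups to give 21.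

## Further compounds

F1 | step 9 | dioxolane triene, methyl (2S,3E,5E)-7-[(tert-butyldimethylsilyl)oxy]-2-[(4E)-5-(1,3-dioxolan-2-yl)-4-methylpent-4-en-1-yl]-2-methylhepta-3,5-dienoate | C1(/C=C(\C)CCC[C@](C)(C(=O)OC)/C=C/C=C/CO[Si](C)(C)C(C)(C)C)OCCO1
F2 | step 9 | dioxolane adduct, 14 with the 9β-CHO as its 1,3-dioxolane | C[C@]12CCC[C@](C)(C(=O)OC)[C@@H]1C=C[C@H](CO[Si](C)(C)C(C)(C)C)[C@@H]2C1OCCO1
F3 | step 4 | hydroxy half-ester, (2R,6E)-8-hydroxy-2-(methoxycarbonyl)-2,6-dimethyloct-6-enoic acid | OC/C=C(\C)CCC[C@](C)(C(=O)O)C(=O)OC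
F4 | step 4 | dihydroxy acid, (2S,6E)-8-hydroxy-2-(hydroxymethyl)-2,6-dimethyloct-6-enoic acid | OC/C=C(\C)CCC[C@](C)(C(=O)O)CO
F5 | step 4 | dihydroxy ester, methyl (2S,6E)-8-hydroxy-2-(hydroxymethyl)-2,6-dimethyloct-6-enoate | OC/C=C(\C)CCC[C@](C)(C(=O)OC)CO
F6 | step 13 | bis-silyl ether of 18 (17,19-bis-OTBS, 9β-vinyl) | C[C@]12CCC[C@](C)(CO[Si](C)(C)C(C)(C)C)[C@@H]1CC[C@H](CO[Si](C)(C)C(C)(C)C)[C@@H]2C=C
F7 | step 13 | C12 alcohol (17,19-bis-OTBS, 9β-CH2CH2OH) | C[C@]12CCC[C@](C)(CO[Si](C)(C)C(C)(C)C)[C@@H]1CC[C@H](CO[Si](C)(C)C(C)(C)C)[C@@H]2CCO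
F8 | step 13 | C12 aldehyde (17,19-bis-OTBS, 9β-CH2CHO) | C[C@]12CCC[C@](C)(CO[Si](C)(C)C(C)(C)C)[C@@H]1CC[C@H](CO[Si](C)(C)C(C)(C)C)[C@@H]2CC=O
F9 | step 13 | (E)-α-alkylidene lactone (17,19-bis-OTBS, C12=C13 exocyclic) | C[C@]12CCC[C@](C)(CO[Si](C)(C)C(C)(C)C)[C@@H]1CC[C@H](CO[Si](C)(C)C(C)(C)C)[C@@H]2C/C=C1\CCOC1=O
F10 | step 13 | bis-silyl butenolide (17,19-bis-OTBS, C13=C14 endocyclic) | C[C@]12CCC[C@](C)(CO[Si](C)(C)C(C)(C)C)[C@@H]1CC[C@H](CO[Si](C)(C)C(C)(C)C)[C@@H]2CCC1=CCOC1=O
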